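The quinone ring (ring A: C1–C4, C4a, C8a) is disconnected at C2=C3 and C4–C4a. Ring B, C1, C2 and the complete side chain come from one aryl 1,3-diketone in which the side-chain carbinol carbon is still a ketone; C3 and C4 come from vinylene carbonate. The key step uses the acidic C2 methylene between the two carbonyls and the single free C–H at C4a, ortho to the C1 carbonyl: rhodium-catalysed ortho C–H formylmethylation, aldol condensation and aromatisation close ring A in one operation as a 2-acyl-1-naphthol. Asymmetric ketone reduction, naphthol-to-quinone oxidation at C4, tigloylation and demethylation then give the target.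

Key step: step 2

Remark: the two naphthazarin tautomers of the target interconvert rapidly, so demethylation of 11 should give the compound as drawn. Atom numbers are those of the naphthalene-1,4-dione core (C2 bears the side chain, C5 and C8 the hydroxyls).

Step 1
Reactants: 1 1-(2,5-dimethoxyphenyl)ethan-1-one (2',5'-dimethoxyacetophenone); 2 4-methylpent-3-enoic acid
Product: 4 1-(2,5-dimethoxyphenyl)-6-methylhept-5-ene-1,3-dione, via 4-methylpent-3-enoyl chloride 3 (not isolated)
Conditions: 2, (COCl)2, cat. DMF, CH2Cl2, 0 °C to rt, evaporate; 1 (2 equiv), LiN(SiMe3)2 (2.1 equiv), THF, –78 °C, then 3 (1 equiv), –78 to 0 °C; aq. NH4Cl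
Reagents that add atoms: oxalyl chloride, O=C(Cl)C(=O)Cl (its chlorine is carried only by intermediate 3 and leaves again on the way to 4)
Why: Crossed Claisen-type C-acylation of the lithium enolate of the methyl ketone by the acid chloride; the second equivalent of enolate deprotonates the more acidic diketone so that only mono-C-acylation should occur, and the low temperature should keep the β,γ-alkene out of conjugation.

Step 2
Reactants: 4 1-(2,5-dimethoxyphenyl)-6-methylhept-5-ene-1,3-dione; 5 vinylene carbonate (1,3-dioxol-2-one)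
Product: 7 1-(1-hydroxy-5,8-dimethoxynaphthalen-2-yl)-4-methylpent-3-en-1-one, via ortho-formylmethyl diketone 6 (not isolated)
Conditions: [Cp*RhCl2]2 (5 mol%), AgSbF6 (20 mol%), NaOAc (50 mol%), 5 (1.5 equiv), ClCH2CH2Cl, 90 °C
Reagents that add atoms: none
Why: Proposed new method: the cationic Cp*Rh catalyst (trivalent rhodium), bound to the C1 carbonyl/enolate oxygen of 4, should cleave the one C–H ortho to that carbonyl (C4a) by concerted metalation–deprotonation, vinylene carbonate then inserts into the aryl–rhodium bond, and β-oxygen elimination with loss of CO2 and protonation leaves arylacetaldehyde 6 (new C4–C4a bond) while rhodium stays trivalent, so no external oxidant is needed. The doubly activated C2 methylene then attacks the aldehyde carbon C3 in a 6-exo-trig (enolendo) aldol closure, and dehydration followed by enolisation at C1 aromatises ring A (new C2=C3 bond). The closest known reaction types are the annulation of aroylacetates, aroylacetonitriles and aroyl sulfoxonium ylides with alkynes to 1-naphthols under Cp*Rh or palladium catalysis and the use of vinylene carbonate as an oxidising acetylene or formylmethyl surrogate in directed C–H annulations; the combination with an open-chain 1-aryl-1,3-diketone is the untested part. No stereocentre is created, since the aldol carbinol is lost on dehydration. The step needs site selectivity at the arene, secured because the other ortho position carries OMe, C- over O-cyclisation, secured by the irreversible aromatisation that follows C-attack, and chemoselectivity against the side-chain alkene, secured because a trisubstituted alkene inserts far more slowly than the electron-rich cis-disubstituted vinylene carbonate.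

Step 3
Reactants: 7 1-(1-hydroxy-5,8-dimethoxynaphthalen-2-yl)-4-methylpent-3-en-1-one
Product: 8 2-[(1S)-1-hydroxy-4-methylpent-3-en-1-yl]-5,8-dimethoxynaphthalen-1-ol
Conditions: RuCl[(S,S)-TsDPEN](p-cymene) (2 mol%), HCO2H/Et3N (5:2), CH2Cl2, rt
Reagents that add atoms: none
Why: Noyori asymmetric transfer hydrogenation of an aryl alkyl ketone, a reaction class that tolerates ortho-hydroxyaryl ketones; with the aryl ring held by a CH–π contact to the η6-arene, the (S,S) catalyst should deliver hydride to the Re face and so set the (S) carbinol, as it does for acetophenone.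

Step 4
Reactants: 8 2-[(1S)-1-hydroxy-4-methylpent-3-en-1-yl]-5,8-dimethoxynaphthalen-1-ol
Product: 9 2-[(1S)-1-hydroxy-4-methylpent-3-en-1-yl]-5,8-dimethoxynaphthalene-1,4-dione
Conditions: (KSO3)2NO (2.5 equiv), aq. KH2PO4, acetone/H2O, 0 °C to rt
Reagents that add atoms: Fremy's salt (dipotassium nitrosodisulfonate), [K+].[K+].[O-]S(=O)(=O)N([O])S(=O)(=O)[O-]
Why: Teuber oxidation of a 1-naphthol with a free para position (C4) to the para-quinone, the C4 oxygen coming from the nitroxyl reagent; the buffered radical conditions should leave the secondary alcohol, the alkene and the stereocentre untouched.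

Step 5
Reactants: 9 2-[(1S)-1-hydroxy-4-methylpent-3-en-1-yl]-5,8-dimethoxynaphthalene-1,4-dione; 10 tiglic acid, (2E)-2-methylbut-2-enoic acid
Product: 11 (1S)-1-(5,8-dimethoxy-1,4-dioxo-1,4-dihydronaphthalen-2-yl)-4-methylpent-3-en-1-yl (2E)-2-methylbut-2-enoate
Conditions: DCC, DMAP (20 mol%), CH2Cl2, 0 °C to rt
Reagents that add atoms: none
Why: Steglich esterification of the only free hydroxyl; the C–O bond at the stereocentre is not broken (retention), and the (E) tiglate is the thermodynamically favoured geometry, so DMAP should not erode it.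

Step 6
Reactants: 11 (1S)-1-(5,8-dimethoxy-1,4-dioxo-1,4-dihydronaphthalen-2-yl)-4-methylpent-3-en-1-yl (2E)-2-methylbut-2-enoate
Product: 13 (1S)-1-(5,8-dihydroxy-1,4-dioxo-1,4-dihydronaphthalen-2-yl)-4-methylpent-3-en-1-yl (2E)-2-methylbut-2-enoate (alkannin tiglate, CNP0373203.1), via naphthalene-1,4,5,8-tetraone ester 12 (not isolated)
Conditions: AgO (4 equiv), 6 M HNO3, 1,4-dioxane, rt, short contact; then aq. Na2S2O4, air
Reagents that add atoms: water, O
Why: Oxidative demethylation of the para-dimethoxy ring by divalent silver oxide gives the diquinone (water supplies the new carbonyl oxygens, methanol leaves), and mild reduction returns one quinone unit to the hydroquinone level, which is the naphthazarin; the ester blocks cyclisation of the side-chain oxygen onto the alkene and the stereocentre is not involved.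

Compound list
1 | 1-(2,5-dimethoxyphenyl)ethan-1-one (2',5'-dimethoxyacetophenone) | CC(=O)c1cc(OC)ccc1OC | starting material
2 | 4-methylpent-3-enoic acid | CC(C)=CCC(=O)O | starting material
3 | 4-methylpent-3-enoyl chloride | CC(C)=CCC(=O)Cl | intermediate
4 | 1-(2,5-dimethoxyphenyl)-6-methylhept-5-ene-1,3-dione | COc1ccc(OC)c(c1)C(=O)CC(=O)CC=C(C)C | intermediate
5 | vinylene carbonate (1,3-dioxol-2-one) | O=C1OC=CO1 | starting material
6 | 1-[3,6-dimethoxy-2-(2-oxoethyl)phenyl]-6-methylhept-5-ene-1,3-dione | COc1ccc(OC)c(C(=O)CC(=O)CC=C(C)C)c1CC=O | intermediate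
7 | 1-(1-hydroxy-5,8-dimethoxynaphthalen-2-yl)-4-methylpent-3-en-1-one | COc1ccc(OC)c2c(O)c(C(=O)CC=C(C)C)ccc12 | intermediate
8 | 2-[(1S)-1-hydroxy-4-methylpent-3-en-1-yl]-5,8-dimethoxynaphthalen-1-ol | O[C@@H](CC=C(C)C)c1ccc2c(OC)ccc(OC)c2c1O | intermediate
9 | 2-[(1S)-1-hydroxy-4-methylpent-3-en-1-yl]-5,8-dimethoxynaphthalene-1,4-dione | O[C@@H](CC=C(C)C)C1=CC(=O)c2c(OC)ccc(OC)c2C1=O | intermediate
10 | tiglic acid, (2E)-2-methylbut-2-enoic acid | C/C=C(\C)C(=O)O | starting material
11 | (1S)-1-(5,8-dimethoxy-1,4-dioxo-1,4-dihydronaphthalen-2-yl)-4-methylpent-3-en-1-yl (2E)-2-methylbut-2-enoate | C/C=C(\C)C(=O)O[C@@H](CC=C(C)C)C1=CC(=O)c2c(OC)ccc(OC)c2C1=O | intermediate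
12 | (1S)-4-methyl-1-(1,4,5,8-tetraoxo-1,4,5,8-tetrahydronaphthalen-2-yl)pent-3-en-1-yl (2E)-2-methylbut-2-enoate | C/C=C(\C)C(=O)O[C@@H](CC=C(C)C)C1=CC(=O)C2=C(C1=O)C(=O)C=CC2=O | intermediate
13 | (1S)-1-(5,8-dihydroxy-1,4-dioxo-1,4-dihydronaphthalen-2-yl)-4-methylpent-3-en-1-yl (2E)-2-methylbut-2-enoate (alkannin tiglate) | C/C=C(\C)C(=O)O[C@@H](CC=C(C)C)C1=CC(=O)c2c(O)ccc(O)c2C1=O | target

Total step count: 6. Longest linear sequence: 6 steps (1 → 4 → 7 → 8 → 9 → 11 → 13).

Steps most likely to fail

Step 2 (proposed new method). The catalyst may be sequestered as an O,O-diketonate chelate so that C–H cleavage at C4a never starts, or the side-chain alkene may migrate into conjugation at 90 °C. The fallback uses known chemistry and buys ring A instead of building it. It sets out from acid chloride 3. The lithium enolate of commercial 5,8-dimethoxy-3,4-dihydronaphthalen-1(2H)-one (COc1ccc(OC)c2C(=O)CCCc12; LiN(SiMe3)2, THF, –78 °C) is C-acylated with 3, as in step 1, to give 5,8-dimethoxy-2-(4-methylpent-3-enoyl)-3,4-dihydronaphthalen-1(2H)-one F1. Dehydrogenation of this enolised 2-acyl-tetralone with DDQ (1,4-dioxane, rt to 60 °C) should aromatise ring A and rejoin the route at 7.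

Step 6. Oxidative or nitrating attack on the electron-rich trisubstituted alkene may outrun oxidation of the dimethoxy ring, which is deactivated by the quinone carbonyls. The fallback avoids oxidants and sets out from 11. Both methyl ethers sit peri to a quinone carbonyl, so BCl3 (CH2Cl2, –78 to –20 °C) should cleave them by chelation-assisted dealkylation to the bis(dichloroboryl) ether (1S)-1-{5,8-bis[(dichloroboranyl)oxy]-1,4-dioxo-1,4-dihydronaphthalen-2-yl}-4-methylpent-3-en-1-yl (2E)-2-methylbut-2-enoate F2. Hydrolysis with cold aq. NaHCO3 then rejoins the route at 13.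

Step 3. The hydrogen-bonded ortho-hydroxy ketone may be reduced slowly and with poor facial selectivity, and the β,γ-alkene may migrate in the amine-containing medium. The fallback masks the phenol and uses a stoichiometric chiral borane; it sets out from 7. Silylation (TBSOTf, 2,6-lutidine, CH2Cl2, 0 °C) should give 1-{1-[(tert-butyldimethylsilyl)oxy]-5,8-dimethoxynaphthalen-2-yl}-4-methylpent-3-en-1-one F3. Reduction with (–)-B-chlorodiisopinocampheylborane (THF, –25 °C, diethanolamine work-up), which gives the (S) carbinol from aryl alkyl ketones and does not hydroborate the alkene, should give (1S)-1-{1-[(tert-butyldimethylsilyl)oxy]-5,8-dimethoxynaphthalen-2-yl}-4-methylpent-3-en-1-ol F4. Desilylation with Bu4NF (THF, 0 °C) rejoins the route at 8.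

Further compounds
F1 | step 2 | 5,8-dimethoxy-2-(4-methylpent-3-enoyl)-3,4-dihydronaphthalen-1(2H)-one (racemic at C2, largely enolised) | COc1ccc(OC)c2C(=O)C(C(=O)CC=C(C)C)CCc12
F2 | step 6 | (1S)-1-{5,8-bis[(dichloroboranyl)oxy]-1,4-dioxo-1,4-dihydronaphthalen-2-yl}-4-methylpent-3-en-1-yl (2E)-2-methylbut-2-enoate | C/C=C(\C)C(=O)O[C@@H](CC=C(C)C)C1=CC(=O)c2c(OB(Cl)Cl)ccc(OB(Cl)Cl)c2C1=O
F3 | step 3 | 1-{1-[(tert-butyldimethylsilyl)oxy]-5,8-dimethoxynaphthalen-2-yl}-4-methylpent-3-en-1-one | CC(C)=CCC(=O)c1ccc2c(OC)ccc(OC)c2c1O[Si](C)(C)C(C)(C)C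
F4 | step 3 | (1S)-1-{1-[(tert-butyldimethylsilyl)oxy]-5,8-dimethoxynaphthalen-2-yl}-4-methylpent-3-en-1-ol | O[C@@H](CC=C(C)C)c1ccc2c(OC)ccc(OC)c2c1O[Si](C)(C)C(C)(C)C
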